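## Retrosynthetic overview

1. The tiglate is put on last by acylation of the C19 carbinol; the C13 carbinol travels as a triethylsilyl ether.
2. The C19 CH2OH and the C3 methylene come from a 3-oxo-19-oate (ester of a chiral auxiliary) by hydrazone/hydride reduction; C18 is added by enolate methylation trans to C20.
3. Rings A and B form in one operation by oxidative free-radical bicyclization of an acyclic E,E-triene β-keto ester: the C4–C5 bond closes ring A, then the C10–C9 bond closes ring B, and oxidation of the C8 radical gives the 8(17)-methylene.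
4. The acyclic β-keto ester comes from an acetoacetate dianion and a C15 allylic bromide.
5. The bromide comes from (2E,6E)-farnesol: asymmetric epoxidation and reductive epoxide opening set C13, and SeO2 oxidation functionalises the terminal (E)-methyl.

Assumption: labdane numbering is used for all ring compounds; (+)-8-phenylmenthol is bought and recovered in step 11, and its sense of induction is taken from the phenyl-shielding model of chelated 8-phenylmenthyl β-keto esters (the (1S,2R,5S) auxiliary leaves open the face that gives the 5α-H/10β-CH3 series).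

## Route

Step 1
Reactants: 1 (2E,6E)-farnesol
Product: 2 (2R,3R)-2,3-epoxyfarnesol
Conditions: Ti(OiPr)4 (5 mol %), D-(−)-diisopropyl tartrate (6 mol %), t-BuOOH, 4 Å MS, CH2Cl2, −20 °C
Reagents that add atoms: tert-butyl hydroperoxide, CC(C)(C)OO
Why: Katsuki–Sharpless asymmetric epoxidation touches only the allylic-alcohol alkene, and the D-(−)-tartrate catalyst delivers oxygen to the face that gives the (2R,3R)-epoxide, whose C3 becomes C13 of the target.

Step 2
Reactants: 2 (2R,3R)-2,3-epoxyfarnesol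
Product: 4 (3R,6E)-nerolidol, via epoxyfarnesyl iodide 3 (not isolated)
Conditions: PPh3, I2, imidazole, THF, 0 °C; then Zn dust, AcOH (cat.), 0 °C → rt
Reagents that add atoms: none
Why: Appel-type iodination of the primary alcohol followed by zinc-mediated reductive β-elimination of the β-iodo epoxide opens the ring without breaking the C3–O bond, so the tertiary allylic carbinol is formed with retention as (3R).

Step 3
Reactants: 4 (3R,6E)-nerolidol
Product: 5 (3R,6E)-nerolidol triethylsilyl ether
Conditions: Et3SiOTf, 2,6-lutidine, CH2Cl2, −78 → 0 °C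
Reagents that add atoms: triethylsilyl trifluoromethanesulfonate, CC[Si](CC)(CC)OS(=O)(=O)C(F)(F)F
Why: silylation of the hindered tertiary alcohol with the silyl triflate masks the hydroxyl, which would otherwise quench the dianion in step 7 and capture C8 as a cyclic ether in step 8.

Step 4
Reactants: 5 (3R,6E)-nerolidol triethylsilyl ether
Product: 6 (2E,6E,10R)-2,6,10-trimethyl-10-(triethylsilyloxy)dodeca-2,6,11-trien-1-ol
Conditions: SeO2 (0.3 equiv), t-BuOOH, salicylic acid (cat.), CH2Cl2, 0 °C → rt, stopped at partial conversion and 5 recycled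
Reagents that add atoms: selenium dioxide, O=[Se]=O (oxygen carrier); tert-butyl hydroperoxide, CC(C)(C)OO (terminal oxidant)
Why: Sharpless catalytic SeO2 allylic oxidation (ene reaction, then [2,3]-sigmatropic shift) attacks the (E)-methyl of the terminal, most electron-rich trisubstituted alkene and gives the (E)-allylic alcohol.

Step 5
Reactants: 6 (2E,6E,10R)-2,6,10-trimethyl-10-(triethylsilyloxy)dodeca-2,6,11-trien-1-ol
Product: 7 (2E,6E,10R)-1-bromo-2,6,10-trimethyl-10-(triethylsilyloxy)dodeca-2,6,11-triene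
Conditions: CBr4, PPh3, CH2Cl2, 0 °C
Reagents that add atoms: carbon tetrabromide, BrC(Br)(Br)Br
Why: Appel bromination is an SN2 displacement at the primary allylic carbinol under neutral conditions, so the alkene geometry and the silyl ether are kept.

Step 6
Reactants: 8 (+)-8-phenylmenthol [(1S,2R,5S)-5-methyl-2-(2-phenylpropan-2-yl)cyclohexan-1-ol], 9 2,2,6-trimethyl-4H-1,3-dioxin-4-one
Product: 10 (+)-8-phenylmenthyl 3-oxobutanoate
Conditions: xylene, 140 °C, acetone distilled off
Reagents that add atoms: none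
Why: thermal retro-[4+2] of the dioxinone gives acetylketene, which the secondary alcohol traps (acetoacetylation) without touching its stereocentres.

Step 7
Reactants: 10 (+)-8-phenylmenthyl 3-oxobutanoate, 7 (2E,6E,10R)-1-bromo-2,6,10-trimethyl-10-(triethylsilyloxy)dodeca-2,6,11-triene
Product: 12 (+)-8-phenylmenthyl (6E,10E,14R)-6,10,14-trimethyl-3-oxo-14-(triethylsilyloxy)hexadeca-6,10,15-trienoate, via dilithium dienolate 11 (not isolated)
Conditions: LiN(iPr)2 (2.1 equiv), THF, 0 °C; then 7, −78 → 0 °C; H2O quench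
Reagents that add atoms: none
Why: Weiler dianion alkylation, in which the more basic terminal (γ) carbanion displaces the primary allylic bromide by SN2 and leaves the E geometry intact.

Step 8
Reactants: 12 (+)-8-phenylmenthyl (6E,10E,14R)-6,10,14-trimethyl-3-oxo-14-(triethylsilyloxy)hexadeca-6,10,15-trienoate
Product: 13 (+)-8-phenylmenthyl (13R)-3-oxo-13-(triethylsilyloxy)-4-demethyl-labda-8(17),14-diene-4α-carboxylate (4β-H, 5α-H, 9α-H, 10β-CH3; C4 enolisable)
Conditions: Mn(OAc)3·2H2O (2.2 equiv), Cu(OAc)2·H2O (1 equiv), Yb(OTf)3 (1 equiv), degassed CF3CH2OH, −5 → 0 °C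
Reagents that add atoms: none
Why: Snider-type Mn(OAc)3/Cu(OAc)2 oxidative free-radical polyene cyclization, in which the trivalent-manganese enolate radical at C4 closes ring A (6-endo, C4–C5) and the C10 radical closes ring B (6-endo, C10–C9) through a chair–chair array of the E,E-diene that gives the trans-decalin with the C9 chain equatorial, the phenyl ring of the auxiliary covers one face of the Yb(OTf)3-chelated keto ester so that C5 adds to the open face and fixes C5, C10 and C9 absolutely, and Cu(OAc)2 oxidises the tertiary C8 radical to the less substituted 8(17)-alkene.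

Step 9
Reactants: 13 (+)-8-phenylmenthyl (13R)-3-oxo-13-(triethylsilyloxy)-4-demethyl-labda-8(17),14-diene-4α-carboxylate
Product: 14 (+)-8-phenylmenthyl (13R)-3-oxo-13-(triethylsilyloxy)labda-8(17),14-dien-19-oate (4α-CH3, 4β-CO2R*)
Conditions: K2CO3, MeI, acetone, 50 °C
Reagents that add atoms: iodomethane, CI
Why: C-alkylation of the β-keto ester enolate, in which the methyl enters the α-face, anti to the axial C10 methyl and on the face the auxiliary leaves open (matched), so the ester ends axial (C19) and the new methyl equatorial (C18).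

Step 10
Reactants: 14 (+)-8-phenylmenthyl (13R)-3-oxo-13-(triethylsilyloxy)labda-8(17),14-dien-19-oate
Product: 15 3-(p-toluenesulfonyl)hydrazone of 14
Conditions: TsNHNH2, EtOH, 75 °C
Reagents that add atoms: p-toluenesulfonyl hydrazide, Cc1ccc(cc1)S(=O)(=O)NN
Why: condensation of the only ketone with the sulfonyl hydrazide under near-neutral conditions that spare the silyl ether, the alkenes and the non-enolisable β-keto ester.

Step 11
Reactants: 15 3-(p-toluenesulfonyl)hydrazone of 14
Product: 16 (13R)-13-(triethylsilyloxy)labda-8(17),14-dien-19-ol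
Conditions: LiAlH4, THF, 0 °C → reflux; aqueous work-up; 8 recovered
Reagents that add atoms: none
Why: Caglioti reduction, in which hydride adds to the C=N bond and loss of p-toluenesulfinate and N2 leaves CH2 at C3, while the same reagent reduces the hindered axial ester to the C19 carbinol and releases the auxiliary; no stereocentre is touched.

Step 12
Reactants: 16 (13R)-13-(triethylsilyloxy)labda-8(17),14-dien-19-ol, 17 tigloyl chloride [(2E)-2-methylbut-2-enoyl chloride]
Product: 18 (13R)-13-(triethylsilyloxy)labda-8(17),14-dien-19-yl tiglate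
Conditions: pyridine, DMAP (cat.), CH2Cl2, 0 °C → rt
Reagents that add atoms: none
Why: DMAP-catalysed acylation of the primary neopentyl alcohol; the weak base avoids vinylketene formation, so the (E)-2-methylbut-2-enoyl unit is transferred unchanged.

Step 13
Reactants: 18 (13R)-13-(triethylsilyloxy)labda-8(17),14-dien-19-yl tiglate
Product: 19 (13R)-13-hydroxylabda-8(17),14-dien-19-yl (2E)-2-methylbut-2-enoate [(4S,5R,9S,10R,13R); target]
Conditions: Bu4NF, THF, 0 °C → rt
Reagents that add atoms: none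
Why: fluoride-mediated desilylation under non-acidic conditions frees the tertiary allylic alcohol without ionising it and leaves the hindered tiglate and both alkenes intact.

## Compound list

1 | (2E,6E)-farnesol | CC(C)=CCC/C(C)=C/CC/C(C)=C/CO | starting material
2 | (2R,3R)-2,3-epoxyfarnesol | CC(C)=CCC/C(C)=C/CC[C@@]1(C)O[C@@H]1CO | intermediate
3 | epoxyfarnesyl iodide, (2S,3R)-2-(iodomethyl)-3-methyl-3-[(3E)-4,8-dimethylnona-3,7-dienyl]oxirane (same spatial arrangement as 2; formed in situ) | CC(C)=CCC/C(C)=C/CC[C@@]1(C)O[C@@H]1CI | intermediate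
4 | (3R,6E)-nerolidol | CC(C)=CCC/C(C)=C/CC[C@@](C)(O)C=C | intermediate
5 | (3R,6E)-nerolidol triethylsilyl ether | CC(C)=CCC/C(C)=C/CC[C@@](C)(O[Si](CC)(CC)CC)C=C | intermediate
6 | (2E,6E,10R)-2,6,10-trimethyl-10-(triethylsilyloxy)dodeca-2,6,11-trien-1-ol | OC/C(C)=C/CC/C(C)=C/CC[C@@](C)(O[Si](CC)(CC)CC)C=C | intermediate
7 | (2E,6E,10R)-1-bromo-2,6,10-trimethyl-10-(triethylsilyloxy)dodeca-2,6,11-triene | BrC/C(C)=C/CC/C(C)=C/CC[C@@](C)(O[Si](CC)(CC)CC)C=C | intermediate
8 | (+)-8-phenylmenthol, (1S,2R,5S)-5-methyl-2-(2-phenylpropan-2-yl)cyclohexan-1-ol | O[C@H]1C[C@@H](C)CC[C@@H]1C(C)(C)c1ccccc1 | starting material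
9 | 2,2,6-trimethyl-4H-1,3-dioxin-4-one | CC1=CC(=O)OC(C)(C)O1 | starting material
10 | (+)-8-phenylmenthyl 3-oxobutanoate | CC(=O)CC(=O)O[C@H]1C[C@@H](C)CC[C@@H]1C(C)(C)c1ccccc1 | intermediate
11 | dilithium dienolate of 10 (formed in situ) | [Li+].[Li+].C=C([O-])C=C([O-])O[C@H]1C[C@@H](C)CC[C@@H]1C(C)(C)c1ccccc1 | intermediate
12 | (+)-8-phenylmenthyl (6E,10E,14R)-6,10,14-trimethyl-3-oxo-14-(triethylsilyloxy)hexadeca-6,10,15-trienoate | O=C(CC(=O)CC/C(C)=C/CC/C(C)=C/CC[C@@](C)(O[Si](CC)(CC)CC)C=C)O[C@H]1C[C@@H](C)CC[C@@H]1C(C)(C)c2ccccc2 | intermediate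
13 | (+)-8-phenylmenthyl (13R)-3-oxo-13-(triethylsilyloxy)-4-demethyl-labda-8(17),14-diene-4α-carboxylate (4β-H, 5α-H, 9α-H, 10β-CH3) | C=C[C@](C)(O[Si](CC)(CC)CC)CC[C@H]1C(=C)CC[C@H]2[C@H](C(=O)O[C@H]3C[C@@H](C)CC[C@@H]3C(C)(C)c4ccccc4)C(=O)CC[C@]12C | intermediate
14 | (+)-8-phenylmenthyl (13R)-3-oxo-13-(triethylsilyloxy)labda-8(17),14-dien-19-oate | C=C[C@](C)(O[Si](CC)(CC)CC)CC[C@H]1C(=C)CC[C@H]2[C@@](C)(C(=O)O[C@H]3C[C@@H](C)CC[C@@H]3C(C)(C)c4ccccc4)C(=O)CC[C@]12C | intermediate
15 | 3-(p-toluenesulfonyl)hydrazone of 14 (C=N geometry not specified) | C=C[C@](C)(O[Si](CC)(CC)CC)CC[C@H]1C(=C)CC[C@H]2[C@@](C)(C(=O)O[C@H]3C[C@@H](C)CC[C@@H]3C(C)(C)c4ccccc4)C(=NNS(=O)(=O)c5ccc(C)cc5)CC[C@]12C | intermediate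
16 | (13R)-13-(triethylsilyloxy)labda-8(17),14-dien-19-ol | C=C[C@](C)(O[Si](CC)(CC)CC)CC[C@H]1C(=C)CC[C@H]2[C@@](C)(CO)CCC[C@]12C | intermediate
17 | tigloyl chloride, (2E)-2-methylbut-2-enoyl chloride | C/C=C(\C)C(=O)Cl | starting material
18 | (13R)-13-(triethylsilyloxy)labda-8(17),14-dien-19-yl tiglate | C=C[C@](C)(O[Si](CC)(CC)CC)CC[C@H]1C(=C)CC[C@H]2[C@@](C)(COC(=O)/C(C)=C/C)CCC[C@]12C | intermediate
19 | (13R)-13-hydroxylabda-8(17),14-dien-19-yl (2E)-2-methylbut-2-enoate, (4S,5R,9S,10R,13R) | C=C[C@](C)(O)CC[C@H]1C(=C)CC[C@H]2[C@@](C)(COC(=O)/C(C)=C/C)CCC[C@]12C | target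

## Step count and risk

Total steps: 13. Longest linear sequence: 12 (steps 1–5 and 7–13, from 1 to 19); step 6 is a one-step side branch.

Steps most likely to fail:

Step 8 (radical bicyclization). The risks are an 8(17)/Δ7 alkene mixture from the copper-mediated elimination, further oxidation of the enolisable product, capture of C8 by the silyl ether oxygen, and erosion of the auxiliary control when Cu(OAc)2 is present. The fallback replaces the oxidative termination by a group-transfer radical cyclization; it sets out from 12 and comes back at 13. Treatment of 12 with NaH and PhSeCl in THF gives the α-phenylseleno β-keto ester F1. Irradiation of F1 with Yb(OTf)3 in CH2Cl2 at −40 °C starts a phenylseleno-transfer chain in which the same chelated, auxiliary-shielded C4 radical closes rings A and B and the C8 radical takes PhSe from another molecule of F1, giving the C8 phenylselenide F2 without any oxidant or cation. Oxidation of F2 with H2O2 and pyridine at 0 °C and selenoxide syn-elimination then gives 13.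

Step 11 (one-pot hydrazone and ester reduction). The hindered C3 hydrazone may add hydride slowly and give some 2-ene by base-induced decomposition. The fallback removes the C3 oxygen by radical deoxygenation and also bypasses step 10; it sets out from 14 and comes back at 16. NaBH4 in MeOH at 0 °C reduces the ketone from the α-face to the 3β-hydroxy ester F3. NaH, CS2 and MeI in THF convert it into the S-methyl xanthate F4. Bu3SnH with AIBN in toluene at 100 °C (Barton–McCombie) gives the 3-deoxy ester F5. LiAlH4 in refluxing THF then reduces the ester to 16 and returns 8.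

Step 4 (SeO2 oxidation). The risks are modest conversion, over-oxidation to the enal and competing attack at the internal alkene. The fallback builds the (E)-allylic alcohol by degradation and olefination; it sets out from 5 and comes back at 6. NBS in aqueous THF at 0 °C gives the terminal bromohydrin F6 (van Tamelen selectivity for the terminal alkene). K2CO3 in MeOH closes it to the terminal epoxide F7. H5IO6 in aqueous THF cleaves the epoxide to the aldehyde F8. The stabilised ylide Ph3P=C(CH3)CO2Et in CH2Cl2 gives the (E)-enoate F9. iBu2AlH in CH2Cl2 at −78 °C reduces F9 to 6.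

## Further compounds

F1 | step 8 | (+)-8-phenylmenthyl (6E,10E,14R)-6,10,14-trimethyl-3-oxo-2-(phenylselanyl)-14-(triethylsilyloxy)hexadeca-6,10,15-trienoate (C2 epimers) | O=C(C([Se]c1ccccc1)C(=O)CC/C(C)=C/CC/C(C)=C/CC[C@@](C)(O[Si](CC)(CC)CC)C=C)O[C@H]2C[C@@H](C)CC[C@@H]2C(C)(C)c3ccccc3
F2 | step 8 | (+)-8-phenylmenthyl (13R)-3-oxo-8-(phenylselanyl)-13-(triethylsilyloxy)-4-demethyl-labd-14-ene-4α-carboxylate (C8 epimers) | C=C[C@](C)(O[Si](CC)(CC)CC)CC[C@H]1C(C)([Se]c5ccccc5)CC[C@H]2[C@H](C(=O)O[C@H]3C[C@@H](C)CC[C@@H]3C(C)(C)c4ccccc4)C(=O)CC[C@]12C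
F3 | step 11 | (+)-8-phenylmenthyl (13R)-3β-hydroxy-13-(triethylsilyloxy)labda-8(17),14-dien-19-oate | C=C[C@](C)(O[Si](CC)(CC)CC)CC[C@H]1C(=C)CC[C@H]2[C@@](C)(C(=O)O[C@H]3C[C@@H](C)CC[C@@H]3C(C)(C)c4ccccc4)[C@@H](O)CC[C@]12C
F4 | step 11 | S-methyl xanthate of F3, (+)-8-phenylmenthyl (13R)-3β-[(methylsulfanyl)carbonothioyl]oxy-13-(triethylsilyloxy)labda-8(17),14-dien-19-oate | C=C[C@](C)(O[Si](CC)(CC)CC)CC[C@H]1C(=C)CC[C@H]2[C@@](C)(C(=O)O[C@H]3C[C@@H](C)CC[C@@H]3C(C)(C)c4ccccc4)[C@@H](OC(=S)SC)CC[C@]12C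
F5 | step 11 | (+)-8-phenylmenthyl (13R)-13-(triethylsilyloxy)labda-8(17),14-dien-19-oate | C=C[C@](C)(O[Si](CC)(CC)CC)CC[C@H]1C(=C)CC[C@H]2[C@@](C)(C(=O)O[C@H]3C[C@@H](C)CC[C@@H]3C(C)(C)c4ccccc4)CCC[C@]12C
F6 | step 4 | (6E,10R)-3-bromo-2,6,10-trimethyl-10-(triethylsilyloxy)dodeca-6,11-dien-2-ol (C3 epimers) | CC(C)(O)C(Br)CC/C(C)=C/CC[C@@](C)(O[Si](CC)(CC)CC)C=C
F7 | step 4 | 2,2-dimethyl-3-[(3E,7R)-3,7-dimethyl-7-(triethylsilyloxy)nona-3,8-dien-1-yl]oxirane (epoxide epimers) | CC1(C)OC1CC/C(C)=C/CC[C@@](C)(O[Si](CC)(CC)CC)C=C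
F8 | step 4 | (4E,8R)-4,8-dimethyl-8-(triethylsilyloxy)deca-4,9-dienal | O=CCC/C(C)=C/CC[C@@](C)(O[Si](CC)(CC)CC)C=C
F9 | step 4 | ethyl (2E,6E,10R)-2,6,10-trimethyl-10-(triethylsilyloxy)dodeca-2,6,11-trienoate | CCOC(=O)/C(C)=C/CC/C(C)=C/CC[C@@](C)(O[Si](CC)(CC)CC)C=C
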